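Dawn was charged 4.14 times as heavily as winter, yet I found its target falling at nearly the same pace, counted as a fraction of the charge. Two rates carry the argument, so I compared them over nearly the same stretch, from the first reading near the top to the last.

| flask | starting material | remark | time |
|---|---|---|---|
| winter | 0.0058 M | run made earlier |  |
| dawn | 0.024 M | run made earlier |  |
| north-west | 0.0050 M |  | 5.0 min |
| south-west | 0.010 M |  | 5.0 min |
| west | 0.020 M |  | 5.0 min |

| run | time / min | target / % |
|---|---|---|
| winter | 0.833 | 63.4 |
| winter | 2.00 | 60.8 |
| winter | 2.50 | 59.4 |
| winter | 4.00 | 58.0 |
| dawn | 0.250 | 65.0 |
| dawn | 0.667 | 64.8 |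
| dawn | 1.50 | 61.4 |
| dawn | 4.00 | 58.3 |

(readings scatter by 0.3 percentage points)

- "hardly changes" means that all values lie within two and a half points (for a concentration: within two and a half percent of the largest)

- [target] at the end for north-west, south-west, west, in this order
- how that number moves from the first to the last of them (falls, then rises / rises, then falls / rises all the way / falls all the way / hardly changes)

Winter's fall: 0.0171 min⁻¹

Dawn's fall: 0.0195 min⁻¹

Dawn's fall over winter's, which I called the fall ratio: 1.14

The minutes cancel in this ratio, but the curve bends and the two stretches differ a little, so its value shifts with the window: taken from dawn's first reading, it came to 1.05. A loss going with the square of the charge gives a fall ratio equal to the charge ratio, and I read one far smaller. Scatter of 0.3 percentage points on falls of 5.4 points and 6.5 points leaves that reading compatible with 1: first-order behaviour. So I reckoned that one percentage serves every charge, and that west should hold 4.00 times the [target] of north-west.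

The forecast gave 0.00286 M, 0.00572 M and 0.01144 M, rises all the way, on the ground that “The percent yield at a given time therefore doesn't depend on concentration”.

The flasks gave 0.00290 M, 0.00580 M and 0.0116 M, rises all the way.

    starting material ⇌ target (K = 2.20, k = 0.170 s⁻¹)
    isomer of the product A ⇌ isomer of the product B (K = 9.10, k = 3.50 × 10⁻⁴ s⁻¹)
    target ⇌ isomer of the product A (K = 0.260, k = 0.00310 s⁻¹)

Between 2.50 min and 5.00 min, west's fall over north-west's was 1.00, beside the 1.14 read from dawn and winter. In north-west, starting material and target relaxed with a half-life of 2.80 s by their step alone, far shorter than the 3.7 min half-life of target by its forward step to isomer of the product A: a pre-equilibrium. At 5.00 min, north-west's target, standing at 58.0%, was made at 0.320 of the rate at which it was used up.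

(The earlier runs and the new flask come from a simulation for an exercise; the scatter is artificial.)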